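## Retrosynthetic overview

1. Calamenene numbering is used in each half (C1 = CHMe, C4 = CH‑iPr, C8 = C–OH); the half joined through C7 is unprimed, the half joined through C5′ is primed. Both benzene rings are opened at once, at C4a–C5 and C4a′–C5′, so the hindered biaryl bond becomes a plain C7(sp3)–C5′(sp3) bond in an acyclic bis(1,3‑diketone).
2. The bis(1,3‑diketone) comes from two C‑acylations of the kinetic enolate of (+)‑menthone (two molecules, which already hold both cyclohexane rings and all four stereocentres) by a C10 diacid.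
3. The diacid comes from α‑alkylation of the dienolate of ethyl 3‑methylbut‑2‑enoate with ethyl 4‑bromo‑3‑methylbut‑2‑enoate; this C–C bond is the future biaryl bond.
4. Ring order: the two saturated rings come ready‑made from (+)‑menthol; the two aromatic rings are formed together in the last step.

Assumption: the SMILES fixes the four stereocentres but not the sense of the biaryl axis, so the target is accepted as either atropisomer or their mixture.

## Route

Step 1
Reactants: 1 (+)-menthol [(1S,2R,5S)-5-methyl-2-(propan-2-yl)cyclohexan-1-ol]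
Product: 2 (+)-menthone [(2R,5S)-5-methyl-2-(propan-2-yl)cyclohexan-1-one]
Conditions: TEMPO (1 mol %), KBr (10 mol %), NaOCl (1.1 equiv), CH2Cl2/aq. NaHCO3, 0 °C
Reagents that add atoms: none
Why: Anelli oxidation (TEMPO/NaOCl) of a secondary alcohol under buffered conditions at 0 °C leaves the epimerisable C2 centre next to the new ketone untouched, so both stereocentres of 2 (2R,5S, the ones needed for 1S,4R in each half of the target) come unchanged from 1.

Step 2
Reactants: 3 ethyl 3-methylbut-2-enoate; 4 ethyl (E)-4-bromo-3-methylbut-2-enoate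
Product: 7 (E)-4-methyl-2-(prop-1-en-2-yl)hex-4-enedioic acid, via lithium dienolate 5 (not isolated), via diethyl ester 6 (not isolated)
Conditions: LiN(iPr)2 (1.1 equiv), THF–DMPU, −78 °C; 4 (0.9 equiv), −78 to −20 °C; then LiOH, MeOH–H2O, 40 °C; HCl to pH 2
Reagents that add atoms: lithium hydroxide, [Li+].[OH-]
Why: Deconjugative α‑alkylation of the lithium dienolate (kinetic attack at Cα, SN2 at the primary allylic bromide, conjugate addition slowed by the β,β‑disubstitution of 4) joins the two C5 units through the future C7–C5′ bond and the crude diester is saponified in the same flask, the new chain CH centre being racemic and destroyed in step 4.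

Step 3
Reactants: 7 (E)-4-methyl-2-(prop-1-en-2-yl)hex-4-enedioic acid; 2 (+)-menthone (two molecules are built into each molecule of product)
Product: 10 (4E)-1,6-bis[(3R,6S)-6-methyl-2-oxo-3-(propan-2-yl)cyclohexyl]-4-methyl-2-(prop-1-en-2-yl)hex-4-ene-1,6-dione, via bis(acyl imidazolide) 8 (not isolated), via menthone lithium enolate 9 (not isolated)
Conditions: 7, CDI (2.1 equiv), THF, rt; separately 2 (6.6 equiv, surplus recovered by distillation), LiN(iPr)2 (6.5 equiv), THF, −78 °C; add 8 to 9, −78 to −40 °C; 1 M HCl
Reagents that add atoms: second equivalent of (+)-menthone 2, O=C1C[C@@H](C)CC[C@@H]1C(C)C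
Why: Claisen‑type C‑acylation of the kinetic lithium enolate of menthone (formed on the CH2 side at −78 °C, so the isopropyl‑bearing centre is never enolised) by both acyl imidazolide groups of 8 takes up two molecules of 2 per molecule of 7 and is driven by formation of the lithium 1,3‑diketonates, four further equivalents of 9 serving only as base for the imidazole set free on activation and for the acidic products, while the new ring and chain CH centres are enolisable and vanish in step 4.

Step 4
Reactants: 10 (4E)-1,6-bis[(3R,6S)-6-methyl-2-oxo-3-(propan-2-yl)cyclohexyl]-4-methyl-2-(prop-1-en-2-yl)hex-4-ene-1,6-dione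
Product: 13 (5R,8S)-2-[(5S,8R)-4-hydroxy-2,5-dimethyl-8-(propan-2-yl)-5,6,7,8-tetrahydronaphthalen-1-yl]-3,8-dimethyl-5-(propan-2-yl)-5,6,7,8-tetrahydronaphthalen-1-ol, via tetrakis(trimethylsilyl) polyenol ether 11 (not isolated), via bis(aryl trimethylsilyl ether) 12 (not isolated)
Conditions: Me3SiOTf (5 equiv), Et3N (8 equiv), PhMe, 0 °C to rt, then 110 °C; then 1 M HCl, THF, rt
Reagents that add atoms: none
Why: Proposed new method: exhaustive soft enolisation/silylation turns each acyl‑diketone arm into a 1,3‑bis(silyloxy)hexa‑1,3,5‑triene (C4a(OSi)=C8a–C8(OSi)=C7–C6=C5 and its primed counterpart ending in C6′=C5′), each of which closes by thermal disrotatory 6π‑electrocyclisation (C5→C4a, C5′→C4a′) and aromatises by loss of Me3SiOH, so both benzene rings and the tetra‑ortho‑substituted axis arise in one operation from the pre‑existing C7–C5′ bond; on the primed arm the dienol ether is expected to form towards C5′H2 (benzylic once the first ring has aromatised, and giving the more substituted diene) rather than the C6′ methyl, and no stereocentre is made or touched (C1/C4 and C1′/C4′ come from menthone, the hindered tertiary C4–H being far less acidic than the doubly activated chain positions); the closest known chemistry is the bis‑silylation of 1,3‑diketones to 1,3‑bis(silyloxy)dienes and the 6π‑electrocyclisation/elimination benzannulation of hexatrienes carrying a leaving group.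

## Compound list

1 | (+)-menthol, (1S,2R,5S)-5-methyl-2-(propan-2-yl)cyclohexan-1-ol | C[C@H]1CC[C@@H]([C@H](C1)O)C(C)C | starting material
2 | (+)-menthone, (2R,5S)-5-methyl-2-(propan-2-yl)cyclohexan-1-one | O=C1C[C@@H](C)CC[C@@H]1C(C)C | intermediate
3 | ethyl 3-methylbut-2-enoate | CCOC(=O)C=C(C)C | starting material
4 | ethyl (E)-4-bromo-3-methylbut-2-enoate (E/Z mixtures are equally usable) | CCOC(=O)/C=C(\C)CBr | starting material
5 | lithium 1-ethoxy-3-methylbuta-1,3-dien-1-olate (dienolate of 3; formed in the flask, not isolated) | CCOC(O[Li])=CC(C)=C | intermediate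
6 | diethyl (E)-4-methyl-2-(prop-1-en-2-yl)hex-4-enedioate, racemic at C2 (formed in the flask, not isolated) | CCOC(=O)C(C(C)=C)C/C(C)=C/C(=O)OCC | intermediate
7 | (E)-4-methyl-2-(prop-1-en-2-yl)hex-4-enedioic acid, racemic at C2 | OC(=O)C(C(C)=C)C/C(C)=C/C(=O)O | intermediate
8 | 1,1′-[(E)-4-methyl-2-(prop-1-en-2-yl)hex-4-enedioyl]bis(1H-imidazole) (formed in the flask, not isolated) | O=C(C(C(C)=C)C/C(C)=C/C(=O)n1ccnc1)n1ccnc1 | intermediate
9 | lithium (3S,6R)-3-methyl-6-(propan-2-yl)cyclohex-1-en-1-olate (kinetic enolate of 2; formed in the flask, not isolated) | [Li]OC1=C[C@@H](C)CC[C@@H]1C(C)C | intermediate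
10 | (4E)-1,6-bis[(3R,6S)-6-methyl-2-oxo-3-(propan-2-yl)cyclohexyl]-4-methyl-2-(prop-1-en-2-yl)hex-4-ene-1,6-dione; epimer mixture at the two ring C1 atoms and chain C2, largely enolised | O=C1C(C(=O)C(C(C)=C)C/C(C)=C/C(=O)C2C(=O)[C@@H](C(C)C)CC[C@@H]2C)[C@@H](C)CC[C@@H]1C(C)C | intermediate
11 | 1,6-bis[(3R,6S)-6-methyl-3-(propan-2-yl)-2-(trimethylsilyloxy)cyclohex-1-en-1-yl]-4-methyl-2-(prop-1-en-2-yl)-1,6-bis(trimethylsilyloxy)hexa-1,3,5-triene (double-bond isomer mixture; formed in the flask, not isolated) | C[Si](C)(C)OC1=C(C(O[Si](C)(C)C)=C(C(C)=C)C=C(C)C=C(O[Si](C)(C)C)C2=C(O[Si](C)(C)C)[C@@H](C(C)C)CC[C@@H]2C)[C@@H](C)CC[C@@H]1C(C)C | intermediate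
12 | bis(trimethylsilyl) ether of 13 (formed in the flask, not isolated) | Cc1cc2c(c(O[Si](C)(C)C)c1-c1c(C)cc(O[Si](C)(C)C)c3c1[C@@H](C(C)C)CC[C@@H]3C)[C@@H](C)CC[C@@H]2C(C)C | intermediate
13 | (5R,8S)-2-[(5S,8R)-4-hydroxy-2,5-dimethyl-8-(propan-2-yl)-5,6,7,8-tetrahydronaphthalen-1-yl]-3,8-dimethyl-5-(propan-2-yl)-5,6,7,8-tetrahydronaphthalen-1-ol, the 7,5′-linked dimer of (1S,4R)-8-hydroxycalamenene (CNP0145304.1; axis not defined) | Cc1cc2c(c(O)c1-c1c(C)cc(O)c3c1[C@@H](C(C)C)CC[C@@H]3C)[C@@H](C)CC[C@@H]2C(C)C | target

## Step count

Total steps: 4. Longest linear sequence: 3 (steps 2 → 3 → 4, or 1 → 3 → 4).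

## Steps most likely to fail, with fallbacks

Step 4, the double benzannulation, is the most likely to fail. The primed arm has two γ positions, and enolisation at the C6′ methyl instead of C5′H2 would close the second ring through the methyl carbon and give a CH2‑bridged isomer. The second closure also has to build a tetra‑ortho‑substituted axis, and the silyl enol ether geometries must equilibrate before closure. The fallback sets out from 10. Treatment with (COCl)2 and catalytic DMF in CH2Cl2 at 0 °C converts each enolised ring carbonyl into the vinylogous acid chloride and gives the bis(β‑chloro enone) (4E)-1,6-bis[(3R,6S)-2-chloro-6-methyl-3-(propan-2-yl)cyclohex-1-en-1-yl]-4-methyl-2-(prop-1-en-2-yl)hex-4-ene-1,6-dione F1. LiN(SiMe3)2 (4.5 equiv) in THF, −78 °C to rt, then removes the doubly activated C7–H and, once the first ring has aromatised, the now benzylic C5′–H. Each trienolate closes by anionic 6π‑electrocyclisation with expulsion of chloride, and acidic work‑up comes back to the route at 13. Both rings still form in one operation, but the neutral thermal silyl‑polyene pathway is replaced by an irreversible, base‑triggered closure with a built‑in leaving group.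

Step 3, the double C‑acylation, is the second risk. The α‑branched acyl imidazolide can be deprotonated to a ketene or give O‑acylation, the reaction may stop at mono‑acylation, and proton exchange between 9 and the menthone regenerated in the flask could epimerise the isopropyl‑bearing centre if the mixture is warmed above −40 °C. The fallback sets out from 2 and 7. Compound 2 is converted (LiN(iPr)2, Me3SiCl, THF, −78 °C) into the kinetic silyl enol ether trimethyl{[(3S,6R)-3-methyl-6-(propan-2-yl)cyclohex-1-en-1-yl]oxy}silane F2. Compound 7 is converted ((COCl)2, cat. DMF, CH2Cl2) into (E)-4-methyl-2-(prop-1-en-2-yl)hex-4-enedioyl dichloride F3. ZnCl2‑promoted C‑acylation of two equivalents of F2 by F3 in CH2Cl2–Et2O (Lewis‑acid acylation of a neutral silyl enol ether, no basic enolate present) comes back to the route at 10.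

Step 2, the alkylation with the bromo enoate, is the third risk. Compound 4 is also a Michael acceptor and is base‑sensitive, and γ‑alkylation or double alkylation can compete. The fallback sets out from dienolate 5. Alkylation with propargyl bromide gives ethyl 2-(prop-1-en-2-yl)pent-4-ynoate F4. Markovnikov hydration catalysed by Ph3PAuCl and AgOTf in aqueous MeOH gives ethyl 4-oxo-2-(prop-1-en-2-yl)pentanoate F5. Horner–Wadsworth–Emmons olefination with triethyl phosphonoacetate and NaH comes back to the route at diester 6 (E/Z mixture, both usable), which is saponified to 7 as in step 2.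

## Further compounds

F1 | step 4 | (4E)-1,6-bis[(3R,6S)-2-chloro-6-methyl-3-(propan-2-yl)cyclohex-1-en-1-yl]-4-methyl-2-(prop-1-en-2-yl)hex-4-ene-1,6-dione | ClC1=C(C(=O)C(C(C)=C)C/C(C)=C/C(=O)C2=C(Cl)[C@@H](C(C)C)CC[C@@H]2C)[C@@H](C)CC[C@@H]1C(C)C
F2 | step 3 | trimethyl{[(3S,6R)-3-methyl-6-(propan-2-yl)cyclohex-1-en-1-yl]oxy}silane | C[Si](C)(C)OC1=C[C@@H](C)CC[C@@H]1C(C)C
F3 | step 3 | (E)-4-methyl-2-(prop-1-en-2-yl)hex-4-enedioyl dichloride | ClC(=O)C(C(C)=C)C/C(C)=C/C(=O)Cl
F4 | step 2 | ethyl 2-(prop-1-en-2-yl)pent-4-ynoate | CCOC(=O)C(C(C)=C)CC#C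
F5 | step 2 | ethyl 4-oxo-2-(prop-1-en-2-yl)pentanoate | CCOC(=O)C(C(C)=C)CC(C)=O
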